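Readings and results were computed on assumed constants; the scatter is artificial.

| setting | violet | ochre | flask |
|---|---|---|---|
| left-handed substrate | 0.50 mM | 0.50 mM | 0.50 mM |
| right-handed substrate | 0.50 mM | 0.50 mM | 0.50 mM |
| solid reagent | 0.50 mM | 0.50 mM | 0.500 mM |
| free catalyst | 10 µM | 6.7 µM | 10 µM |
| remark | the very flask that is asked about, followed so far | run made earlier |  |

violet run (percent of the left-handed substrate and right-handed substrate together charged)

| time / s | left-handed product / % | left-handed substrate / % |
|---|---|---|
| 10.0 | 0 | 48.8 |
| 15.0 | 0.5 | 47.1 |
| 25.0 | 5.1 | 44.8 |
| 50.0 | 9.7 | 37.0 |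
| 90.0 | 17.0 | 31.6 |

ochre run (percent of the left-handed substrate and right-handed substrate together charged)

| time / min | left-handed product / % | left-handed substrate / % |
|---|---|---|
| 0.250 | 2.2 | 48.1 |
| 0.500 | 5.8 | 44.9 |
| 0.833 | 8.9 | 42.2 |
| 1.50 | 13.7 | 38.6 |
| 3.00 | 22.1 | 27.5 |

(scatter of a reading: 1 percentage point)

- apparent order in free catalyst when 50% of the left-handed substrate and right-handed substrate together are converted (percent change of the rate of making left-handed product for one percent more free catalyst charged)

- free catalyst is single-handed; left-handed substrate and right-handed substrate are mirror images of each other, charged as a racemate, each of them at the stated concentration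
- as a solid, counted per litre of solution: solid reagent
- at the start none of the solid reagent is in solution

1. I began from the left-handed product, which in the violet run was made at 0.132 mM min⁻¹ between 15.0 s and 90.0 s, and I took its rate to be proportional to the catalyst and to the solid reagent in solution.

2. The solid reagent charge was half of both substrates together, so I treated it as the limiting reagent, used one for one, and expected 50% conversion to bring it close to its end.

3. But I assumed that the catalyst holds substrate before the reagent arrives, so converted substrate runs ahead of reagent used, and the reagent left at 50% equals the substrate so held. With one substrate per catalyst, its ceiling, catalyst charge over reagent charge, is 2.00%.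

4. Against its charge, the reagent factor in the rate had therefore shrunk by at least 50.0. As what remains scales with the catalyst charged, and the rate carries the catalyst once more, I reckoned an order of 2.

5. The forecast gave 0.9, reasoning that “dissolved reagent is fixed by conversion”, and there my reckoning differed.

6. The flask gave 2.0.

    free catalyst + left-handed substrate ⇌ catalyst intermediate A (K = 1300 M⁻¹, k = 3.77 × 10⁵ M⁻¹ s⁻¹)
    free catalyst + right-handed substrate ⇌ catalyst intermediate B (K = 2500 M⁻¹, k = 13800 M⁻¹ s⁻¹)
    coupling partner + catalyst intermediate A → free catalyst + left-handed product (k = 3010 M⁻¹ s⁻¹)
    coupling partner + catalyst intermediate B → free catalyst + right-handed product (k = 248 M⁻¹ s⁻¹)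
    solid reagent ⇌ coupling partner, rate k5*(cs5 - [coupling partner]) while solid is left; crystals form when [coupling partner] > cs5 (solubility = 0.470 mM, k = 0.135 s⁻¹)

7. At 19.4 min the flask made left-handed product at 6.43 × 10⁻⁴ mM min⁻¹, lower than the early 0.132 mM min⁻¹. The ochre run has a ceiling of 1.34%, and squaring the ratio of ceilings gives it 2.89 × 10⁻⁴ mM min⁻¹ at 50% conversion.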